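## Plan

- Feature: number the central ring C1 (OMe), C2 (H), C3 (OH), C4 and C6 (4‑hydroxybenzyl arms), C5 (phenethyl). The chain C5–Cα–Cβ–phenyl is a two‑carbon bridge between two aryl groups, which is what a vinylboron unit becomes when one aryl group migrates from boron to Cα and a second aryl group is delivered to Cβ.
- Retrosynthetic cuts, in order: the three O–CH2Ph bonds (C3–O and both arm phenols); Cα–H back to Cα–B; C5–Cα and Cβ–phenyl together; C4–CH2 and C6–CH2 (to a 2,4‑diiodide and a benzylzinc reagent); the two C–I bonds; the C3 O–benzyl bond.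
- Forward: no ring is formed. 3‑Bromo‑5‑methoxyphenol is benzylated and iodinated on both sides of bromine; both arms are attached by Negishi coupling; the C5 bromide is converted into a vinylboron ate complex and coupled with phenyl triflate; boron is replaced by hydrogen; one hydrogenolysis frees all three phenols.
- The C3 oxygen is carried as a benzyl ether rather than a methyl ether, so no late selective demethylation is needed.
- Stereochemistry: the target has no stereocentre. The only stereocentre on the route (Cα–B in 11) forms without need for control and is removed in step 6.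

Key step: step 5

Remark on the chemistry: the target is achiral, so there is no enantiomer to select; 3‑bromo‑5‑methoxyphenol is taken as a catalogue compound.

## Route

Step 1
Reactants: 1 3‑bromo‑5‑methoxyphenol
Product: 2 1‑(benzyloxy)‑3‑bromo‑5‑methoxybenzene
Conditions: BnBr, K2CO3, DMF, rt
Reagents that add atoms: benzyl bromide, BrCc1ccccc1
Why: Williamson ether synthesis, in which the phenoxide formed with carbonate is O‑alkylated by benzyl bromide (SN2) while the aryl bromide and methyl ether are inert.

Step 2
Reactants: 2 1‑(benzyloxy)‑3‑bromo‑5‑methoxybenzene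
Product: 3 1‑(benzyloxy)‑3‑bromo‑2,4‑diiodo‑5‑methoxybenzene
Conditions: NIS (2.3 equiv), TFA (cat.), MeCN, rt to 40 °C
Reagents that add atoms: N‑iodosuccinimide, O=C1CCC(=O)N1I
Why: Electrophilic aromatic iodination, in which each alkoxy group directs to its para position and both of these positions flank bromine, so two iodinations should give the 2,4‑diiodide and spare the ortho,ortho position between the oxygens, in line with the usual 2,6‑dihalogenation of 1‑substituted 3,5‑dialkoxybenzenes.

Step 3
Reactants: 4 4‑(benzyloxy)benzyl chloride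
Product: 5 4‑(benzyloxy)benzylzinc chloride (kept as a titrated THF solution)
Conditions: Zn dust (activated with BrCH2CH2Br/TMSCl), LiCl, THF, 25 °C
Reagents that add atoms: zinc, [Zn]
Why: Lithium chloride‑promoted direct insertion of zinc into a benzylic chloride, which tolerates the aryl benzyl ether and should give a stable benzylzinc solution with little Wurtz dimer.

Step 4
Reactants: 3 1‑(benzyloxy)‑3‑bromo‑2,4‑diiodo‑5‑methoxybenzene; 5 4‑(benzyloxy)benzylzinc chloride (2.4 equiv)
Product: 6 1‑(benzyloxy)‑2,4‑bis[4‑(benzyloxy)benzyl]‑3‑bromo‑5‑methoxybenzene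
Conditions: Pd(dba)2 (5 mol%), P(2‑furyl)3 (10 mol%), THF, 25 to 50 °C
Reagents that add atoms: none
Why: Twofold Negishi cross‑coupling, in which palladium(0) inserts into C–I far faster than into the C–Br bond (which ends up shielded between two benzyl arms) and benzylzinc reagents transmetalate readily even at ortho,ortho'‑disubstituted arylpalladium centres.

Step 5
Reactants: 6 1‑(benzyloxy)‑2,4‑bis[4‑(benzyloxy)benzyl]‑3‑bromo‑5‑methoxybenzene; 7 vinylboronic acid pinacol ester; 8 phenyl trifluoromethanesulfonate
Product: 11 2‑{1‑[3‑(benzyloxy)‑2,6‑bis(4‑(benzyloxy)benzyl)‑5‑methoxyphenyl]‑2‑phenylethyl}‑4,4,5,5‑tetramethyl‑1,3,2‑dioxaborolane (racemic), via aryllithium 9 (not isolated), via lithium vinylboron ate complex 10 (not isolated)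
Conditions: t‑BuLi (2.0 equiv), THF/Et2O, −78 °C; 7, −78 °C to rt; evaporate; NaOTf, Pd(OAc)2 (2 mol%), MandyPhos (2.4 mol%, either enantiomer), 8, THF, 60 °C
Reagents that add atoms: none
Why: Bromine–lithium exchange at −78 °C outruns deprotonation of the benzylic and benzyloxy CH2 groups, and aryllithium 9 adds to the boron of 7 to give ate complex 10. Oxidative addition of 8 gives a cationic phenylpalladium(II) species that binds the vinyl group, the aryl group on boron then shifts to Cα anti to palladium (1,2‑metalate rearrangement) and reductive elimination joins Cβ to phenyl, so that C5–Cα and Cβ–phenyl form in one operation and no ring closes. The closest known reaction is the palladium‑catalysed conjunctive cross‑coupling of aryllithium‑derived vinylboron pinacol ate complexes with aryl triflates, applied here to an ortho,ortho'‑disubstituted migrating group at the limit of that scope. The only new stereocentre, the boron‑bearing Cα, needs no control because step 6 replaces boron by hydrogen, so the sense of induction of the ligand is immaterial. The selectivity required is conjunctive coupling over direct aryl transfer to palladium and over β‑hydride elimination: the chelating diphosphine and the triflate counter‑ion keep palladium cationic and alkene‑bound, sodium triflate removes the bromide that would otherwise block that site, and the two flanking benzyl arms hinder transmetalation of the aryl group. Regiochemistry is fixed by the mechanism, since only the carbon ligand on boron can migrate and it can only reach Cα.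

Step 6
Reactants: 11 2‑{1‑[3‑(benzyloxy)‑2,6‑bis(4‑(benzyloxy)benzyl)‑5‑methoxyphenyl]‑2‑phenylethyl}‑4,4,5,5‑tetramethyl‑1,3,2‑dioxaborolane
Product: 12 1‑(benzyloxy)‑2,4‑bis[4‑(benzyloxy)benzyl]‑5‑methoxy‑3‑(2‑phenylethyl)benzene
Conditions: TBAF·3H2O (3 equiv), toluene, 60 °C
Reagents that add atoms: none
Why: Fluoride‑promoted protodeboronation of a benzylic boronic ester, in which fluoride adds to boron and the benzylic C–B bond of the resulting ate complex is protonated by water with the aryl ring stabilising the developing negative charge, while benzyl and methyl ethers are inert to fluoride.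

Step 7
Reactants: 12 1‑(benzyloxy)‑2,4‑bis[4‑(benzyloxy)benzyl]‑5‑methoxy‑3‑(2‑phenylethyl)benzene
Product: 13 2,4‑bis(4‑hydroxybenzyl)‑5‑methoxy‑3‑(2‑phenylethyl)phenol (IN1158)
Conditions: H2 (1 atm), 10% Pd/C, EtOAc/MeOH, rt
Reagents that add atoms: none
Why: Catalytic hydrogenolysis of aryl benzyl ethers over palladium should cleave the three O–CH2Ph bonds and leave the methyl ether, the diarylmethane CH2 groups and the bibenzyl bridge untouched.

## Compound list

1 | 3‑bromo‑5‑methoxyphenol | COc1cc(O)cc(Br)c1 | starting material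
2 | 1‑(benzyloxy)‑3‑bromo‑5‑methoxybenzene | COc1cc(Br)cc(OCc2ccccc2)c1 | intermediate
3 | 1‑(benzyloxy)‑3‑bromo‑2,4‑diiodo‑5‑methoxybenzene | COc1cc(OCc2ccccc2)c(I)c(Br)c1I | intermediate
4 | 4‑(benzyloxy)benzyl chloride | ClCc1ccc(OCc2ccccc2)cc1 | starting material
5 | 4‑(benzyloxy)benzylzinc chloride | Cl[Zn]Cc1ccc(OCc2ccccc2)cc1 | intermediate
6 | 1‑(benzyloxy)‑2,4‑bis[4‑(benzyloxy)benzyl]‑3‑bromo‑5‑methoxybenzene | COc1cc(OCc2ccccc2)c(Cc2ccc(OCc3ccccc3)cc2)c(Br)c1Cc1ccc(OCc2ccccc2)cc1 | intermediate
7 | vinylboronic acid pinacol ester | C=CB1OC(C)(C)C(C)(C)O1 | starting material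
8 | phenyl trifluoromethanesulfonate | O=S(=O)(Oc1ccccc1)C(F)(F)F | starting material
9 | [3‑(benzyloxy)‑2,6‑bis(4‑(benzyloxy)benzyl)‑5‑methoxyphenyl]lithium | [Li]c1c(Cc2ccc(OCc3ccccc3)cc2)c(OC)cc(OCc2ccccc2)c1Cc1ccc(OCc2ccccc2)cc1 | intermediate
10 | lithium aryl(vinyl)pinacolatoborate (ate complex of 9 and 7) | [Li+].C=C[B-]1(OC(C)(C)C(C)(C)O1)c1c(Cc2ccc(OCc3ccccc3)cc2)c(OC)cc(OCc2ccccc2)c1Cc1ccc(OCc2ccccc2)cc1 | intermediate
11 | 2‑{1‑[3‑(benzyloxy)‑2,6‑bis(4‑(benzyloxy)benzyl)‑5‑methoxyphenyl]‑2‑phenylethyl}‑4,4,5,5‑tetramethyl‑1,3,2‑dioxaborolane (racemic) | COc1cc(OCc2ccccc2)c(Cc2ccc(OCc3ccccc3)cc2)c(C(Cc2ccccc2)B2OC(C)(C)C(C)(C)O2)c1Cc1ccc(OCc2ccccc2)cc1 | intermediate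
12 | 1‑(benzyloxy)‑2,4‑bis[4‑(benzyloxy)benzyl]‑5‑methoxy‑3‑(2‑phenylethyl)benzene | COc1cc(OCc2ccccc2)c(Cc2ccc(OCc3ccccc3)cc2)c(CCc2ccccc2)c1Cc1ccc(OCc2ccccc2)cc1 | intermediate
13 | 2,4‑bis(4‑hydroxybenzyl)‑5‑methoxy‑3‑(2‑phenylethyl)phenol (IN1158) | COc1cc(O)c(Cc2ccc(O)cc2)c(CCc2ccccc2)c1Cc1ccc(O)cc1 | target

## Step count and risks

Total steps: 7. Longest linear sequence: 6 (steps 1, 2, 4, 5, 6, 7); step 3 is a one‑step side branch that joins at step 4.

Steps most likely to fail:

1. Step 5. The 1,2‑shift of the doubly ortho‑substituted aryl group may be slow, so that direct aryl transfer to palladium or protonation of the aryllithium or ate complex takes over; proton transfer from a diarylmethane CH2 to the aryllithium before it reaches boron is a second possible loss. Fallback: starting from bromide 6, a copper‑free Sonogashira coupling with phenylacetylene (PdCl2(MeCN)2, XPhos, Cs2CO3, MeCN, 80 °C) should give 1‑(benzyloxy)‑2,4‑bis[4‑(benzyloxy)benzyl]‑5‑methoxy‑3‑(phenylethynyl)benzene F1. Hydrogenation over Pd/C (H2, EtOAc/MeOH) would then saturate the triple bond and cleave the three benzyl ethers in the same operation, rejoining the route at target 13.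

2. Step 6. Fluoride may attack the crowded boron only sluggishly, or protonolysis of the C–B bond may stall. Fallback: starting from boronate 11, oxidation (H2O2, NaOH, THF/H2O, 0 °C to rt) should give 1‑[3‑(benzyloxy)‑2,6‑bis(4‑(benzyloxy)benzyl)‑5‑methoxyphenyl]‑2‑phenylethanol F2 (racemic). Syn‑elimination with Burgess reagent (toluene, 50 °C) is chosen over acid so that no benzylic cation can cyclise onto a neighbouring benzyl arm, and should give 1‑(benzyloxy)‑2,4‑bis[4‑(benzyloxy)benzyl]‑5‑methoxy‑3‑[(E)‑2‑phenylethenyl]benzene F3. Hydrogenation over Pd/C would reduce the alkene and remove the three benzyl groups, rejoining the route at target 13.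

3. Step 4. Coupling at the second, more crowded iodide may be incomplete, with hydrodeiodination or late insertion into the C–Br bond eroding the product. Fallback: starting from aryl bromide 2 and benzyl chloride 4 (2.1 equiv), a twofold Friedel–Crafts benzylation in hexafluoroisopropanol at rt would place both arms para to the alkoxy groups, the same positions that iodine takes in step 2, and give bromide 6 directly without diiodide 3 or zinc reagent 5. A third benzylation between the two oxygens would have to be held back by stoichiometry. The fallback rejoins the route at 6 and makes no new compound.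

## Further compounds

F1 | step 5 | 1‑(benzyloxy)‑2,4‑bis[4‑(benzyloxy)benzyl]‑5‑methoxy‑3‑(phenylethynyl)benzene | COc1cc(OCc2ccccc2)c(Cc2ccc(OCc3ccccc3)cc2)c(C#Cc2ccccc2)c1Cc1ccc(OCc2ccccc2)cc1
F2 | step 6 | 1‑[3‑(benzyloxy)‑2,6‑bis(4‑(benzyloxy)benzyl)‑5‑methoxyphenyl]‑2‑phenylethanol (racemic) | COc1cc(OCc2ccccc2)c(Cc2ccc(OCc3ccccc3)cc2)c(C(O)Cc2ccccc2)c1Cc1ccc(OCc2ccccc2)cc1
F3 | step 6 | 1‑(benzyloxy)‑2,4‑bis[4‑(benzyloxy)benzyl]‑5‑methoxy‑3‑[(E)‑2‑phenylethenyl]benzene | COc1cc(OCc2ccccc2)c(Cc2ccc(OCc3ccccc3)cc2)c(/C=C/c2ccccc2)c1Cc1ccc(OCc2ccccc2)cc1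
F0 | step 4 | none | none
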